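**Retrosynthetic overview** (ring A = diprenylated benzoate ring, ring B = seven-membered dioxepinone, ring C = tetraoxygenated benzene, ring D = pyran)
1. Ring B is closed last. The lactone C(=O)–O bond is cut back to seco acid 24, which is closed by high-dilution carbodiimide lactonisation.
2. The diaryl ether comes from the ring A phenoxide and bromoquinone 20 (oxa-Michael addition–elimination). Reduction of the quinone then frees both ring C hydroxyls without protecting groups.
3. Ring D is the key ring closure and is formed first, by ring-closing metathesis of the styrene/1,1-dimethylallyl ether 18 to chromene 19. Ring C comes from 2,5-dimethoxybenzaldehyde.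
4. Ring A fragment 7 comes from 2,4,6-trihydroxybenzoic acid. Both prenyl groups are set by a double Claisen rearrangement followed by cross metathesis.
5. The ring order is D (metathesis), then B (lactonisation). Rings A and C are bought as arenes, and the three branches meet at steps 10 and 14.

Assumption: the SMILES has no stereocentre and its only ring olefin is necessarily cis, so the target is achiral and no configuration has to be set.

**Fragment A (ring A)**

Step 1
Reactants: 1 2,4,6-trihydroxybenzoic acid (dried azeotropically)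
Product: 2 2-(trimethylsilyl)ethyl 2,4,6-trihydroxybenzoate
Conditions: Me3SiCH2CH2OH (1.1 equiv), PPh3, DIAD, THF, 0 °C to rt
Reagents that add atoms: 2-(trimethylsilyl)ethanol, C[Si](C)(C)CCO
Why: Mitsunobu esterification, in which only the strongly acidic carboxyl group (not the phenols) is alkylated by the primary alkoxyphosphonium ion, giving a fluoride-labile ester that withstands the later thermal step.

Step 2
Reactants: 2 2-(trimethylsilyl)ethyl 2,4,6-trihydroxybenzoate
Product: 3 2-(trimethylsilyl)ethyl 2,4-bis(allyloxy)-6-hydroxybenzoate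
Conditions: allyl bromide (2.1 equiv), K2CO3, acetone, reflux
Reagents that add atoms: allyl bromide, C=CCBr
Why: Williamson etherification, in which the 4-OH and one ortho OH react while the last ortho OH stays free because it is hydrogen-bonded to the ester carbonyl.

Step 3
Reactants: 3 2-(trimethylsilyl)ethyl 2,4-bis(allyloxy)-6-hydroxybenzoate
Product: 5 2-(trimethylsilyl)ethyl 3,5-diallyl-2,4,6-trihydroxybenzoate, via mono-rearranged phenol 4 (not isolated)
Conditions: PhNEt2, 195 °C, sealed tube, Ar
Reagents that add atoms: none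
Why: Double aromatic Claisen rearrangement, in which the two allyl groups can only end on C3 and C5 (by an ortho shift, or by an ortho shift followed by a Cope shift to the para site), so every pathway gives the same product.

Step 4
Reactants: 5 2-(trimethylsilyl)ethyl 3,5-diallyl-2,4,6-trihydroxybenzoate
Product: 6 2-(trimethylsilyl)ethyl 3,5-diallyl-4-[(tert-butyldimethylsilyl)oxy]-2,6-dihydroxybenzoate
Conditions: TBSCl (1.05 equiv), imidazole, DMF, 0 °C to rt
Reagents that add atoms: tert-butyldimethylsilyl chloride, CC(C)(C)[Si](C)(C)Cl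
Why: Chemoselective O-silylation, in which the para OH is the most acidic and is not chelated, while both ortho OH groups are tied up in hydrogen bonds to the ester.

Step 5
Reactants: 6 2-(trimethylsilyl)ethyl 3,5-diallyl-4-[(tert-butyldimethylsilyl)oxy]-2,6-dihydroxybenzoate
Product: 7 2-(trimethylsilyl)ethyl 4-[(tert-butyldimethylsilyl)oxy]-2,6-dihydroxy-3,5-bis(3-methylbut-2-en-1-yl)benzoate
Conditions: second-generation Grubbs catalyst RuCl2(=CHPh)(PCy3)(H2IMes) (5 mol %), 2-methylbut-2-ene/CH2Cl2, 40 °C, sealed flask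
Reagents that add atoms: 2-methylbut-2-ene, CC=C(C)C
Why: Olefin cross metathesis with a large excess of 2-methylbut-2-ene turns both terminal allyl groups into the unreactive trisubstituted prenyl olefins, and chelated phenols and silyl groups are tolerated.

**Reagent branch**

Step 6
Reactants: 8 2-methylbut-3-en-2-ol
Product: 10 methyl (2-methylbut-3-en-2-yl) carbonate, via lithium alkoxide 9 (not isolated)
Conditions: n-BuLi, THF, −78 to 0 °C; then ClCO2Me, 0 °C to rt
Reagents that add atoms: methyl chloroformate, COC(=O)Cl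
Why: O-acylation of the preformed tertiary alkoxide by the chloroformate is fast and avoids the acid-induced ionisation of the tertiary allylic alcohol.

**Fragment B (rings C and D)**

Step 7
Reactants: 11 2,5-dimethoxybenzaldehyde
Product: 13 2,5-dimethoxyphenol, via aryl formate 12 (not isolated)
Conditions: mCPBA, CH2Cl2, 0 °C to rt, aq NaHCO3 wash; then K2CO3 (cat.), MeOH, rt
Reagents that add atoms: mCPBA, OOC(=O)c1cccc(Cl)c1
Why: Baeyer–Villiger (Dakin-type) oxidation, in which the electron-rich aryl group migrates in preference to hydrogen and the formate is removed by mild methanolysis.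

Step 8
Reactants: 13 2,5-dimethoxyphenol
Product: 15 2-hydroxy-3,6-dimethoxybenzaldehyde, via hydroxymethylphenol 14 (not isolated)
Conditions: MgCl2, Et3N, (CH2O)n, MeCN, reflux; 1 M HCl work-up
Reagents that add atoms: paraformaldehyde (reacts as formaldehyde), C=O
Why: Casnati–Skattebøl ortho-formylation, in which the magnesium phenoxide delivers formaldehyde to the only free ortho carbon and a second formaldehyde oxidises the benzylic alkoxide by hydride transfer.

Step 9
Reactants: 15 2-hydroxy-3,6-dimethoxybenzaldehyde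
Product: 16 5-bromo-2-hydroxy-3,6-dimethoxybenzaldehyde
Conditions: NBS (1.0 equiv), MeCN, 0 °C
Reagents that add atoms: N-bromosuccinimide, O=C1CCC(=O)N1Br
Why: Electrophilic aromatic bromination goes to C5 because that position is para to OH, ortho to the 6-OMe and meta to CHO, so all three directing effects agree.

Step 10
Reactants: 16 5-bromo-2-hydroxy-3,6-dimethoxybenzaldehyde; 10 methyl (2-methylbut-3-en-2-yl) carbonate
Product: 17 5-bromo-3,6-dimethoxy-2-[(2-methylbut-3-en-2-yl)oxy]benzaldehyde
Conditions: Pd(PPh3)4 (3 mol %), THF, 0 °C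
Reagents that add atoms: none
Why: Tsuji–Trost O-allylation, in which zerovalent palladium ionises the carbonate and the phenoxide attacks the more substituted terminus of the dimethylallyl complex under kinetic control, while the electron-rich C–Br bond is inert at 0 °C.

Step 11
Reactants: 17 5-bromo-3,6-dimethoxy-2-[(2-methylbut-3-en-2-yl)oxy]benzaldehyde
Product: 18 1-bromo-2,5-dimethoxy-4-[(2-methylbut-3-en-2-yl)oxy]-3-vinylbenzene
Conditions: Ph3PCH3Br, KOtBu, THF, 0 °C
Reagents that add atoms: methyltriphenylphosphonium bromide, C[P+](c1ccccc1)(c1ccccc1)c1ccccc1.[Br-]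
Why: Wittig methylenation, in which the small unstabilised ylide reaches the flanked aldehyde and the basic, cold medium leaves the acid- and heat-sensitive tertiary allyl ether untouched.

Step 12 (key ring closure, ring D)
Reactants: 18 1-bromo-2,5-dimethoxy-4-[(2-methylbut-3-en-2-yl)oxy]-3-vinylbenzene
Product: 19 6-bromo-5,8-dimethoxy-2,2-dimethyl-2H-chromene
Conditions: second-generation Grubbs catalyst RuCl2(=CHPh)(PCy3)(H2IMes) (3 mol %), CH2Cl2 (0.01 M), 40 °C
Reagents that add atoms: none
Why: Ring-closing metathesis, in which the ruthenium alkylidene loads on the styrene and closes onto the neighbouring vinyl group, helped by the gem-dimethyl effect and by loss of ethylene, and no prenyl olefin is present at this stage.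

Step 13
Reactants: 19 6-bromo-5,8-dimethoxy-2,2-dimethyl-2H-chromene
Product: 20 6-bromo-2,2-dimethyl-2H-chromene-5,8-dione
Conditions: (NH4)2Ce(NO3)6 (2.2 equiv), MeCN/H2O, 0 °C, 15 min
Reagents that add atoms: water, O
Why: Oxidative demethylation by tetravalent cerium, in which two one-electron oxidations of the para-dimethoxyarene with ipso attack of water give the quinone within minutes, faster than any attack on the chromene olefin.

**Union and endgame**

Step 14
Reactants: 7 2-(trimethylsilyl)ethyl 4-[(tert-butyldimethylsilyl)oxy]-2,6-dihydroxy-3,5-bis(3-methylbut-2-en-1-yl)benzoate; 20 6-bromo-2,2-dimethyl-2H-chromene-5,8-dione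
Product: 22 2-(trimethylsilyl)ethyl 4-[(tert-butyldimethylsilyl)oxy]-2-[(2,2-dimethyl-5,8-dioxo-5,8-dihydro-2H-chromen-6-yl)oxy]-6-hydroxy-3,5-bis(3-methylbut-2-en-1-yl)benzoate, via sodium phenoxide 21 (not isolated)
Conditions: NaH (1.0 equiv), THF/DMF, 0 °C; then added slowly to 20, −20 °C to rt
Reagents that add atoms: none
Why: Oxa-Michael addition–elimination, in which the pyran oxygen deactivates the C5 carbonyl so attack goes to C6 (beta to the C8 carbonyl and carrying bromide); the two phenols of 7 are equivalent and its ring has no free carbon, so only one O-arylation product can form.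

Step 15
Reactants: 22 aryloxyquinone
Product: 23 2-(trimethylsilyl)ethyl 4-[(tert-butyldimethylsilyl)oxy]-2-[(5,8-dihydroxy-2,2-dimethyl-2H-chromen-6-yl)oxy]-6-hydroxy-3,5-bis(3-methylbut-2-en-1-yl)benzoate
Conditions: Na2S2O4, THF/H2O, rt, Ar
Reagents that add atoms: none
Why: Dithionite reduction of the quinone to the hydroquinone is selective over olefins, ester and silyl groups, and it creates the C5 and C8 hydroxyls of ring C.

Step 16
Reactants: 23 hydroquinone diaryl ether
Product: 24 2-[(5,8-dihydroxy-2,2-dimethyl-2H-chromen-6-yl)oxy]-4,6-dihydroxy-3,5-bis(3-methylbut-2-en-1-yl)benzoic acid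
Conditions: Bu4NF (6 equiv), degassed THF, 0 °C to rt, Ar; cold dilute HCl to pH 3–4, used crude at once
Reagents that add atoms: none
Why: Fluoride-induced desilylation cleaves the aryl silyl ether and fragments the beta-silylethyl ester in one operation, without the acid or hydroxide that would harm the prenyl groups, the chromene or the decarboxylation-prone acid.

Step 17 (ring B)
Reactants: 24 seco acid
Product: 26 garcinisidone E, via O-acylisourea 25 (not isolated)
Conditions: DCC (1.3 equiv), DMAP, DMAP·HCl, CH2Cl2 (2 mM, syringe-pump addition), rt, Ar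
Reagents that add atoms: none
Why: Keck-type carbodiimide lactonisation at high dilution, in which only the C5 hydroxyl ortho to the ether bridge can reach the activated carboxyl (seven-membered ring), so the other three phenols need no protection.

**Compound list**
1 | 2,4,6-trihydroxybenzoic acid | OC(=O)c1c(O)cc(O)cc1O | starting material
2 | 2-(trimethylsilyl)ethyl 2,4,6-trihydroxybenzoate | C[Si](C)(C)CCOC(=O)c1c(O)cc(O)cc1O | intermediate
3 | 2-(trimethylsilyl)ethyl 2,4-bis(allyloxy)-6-hydroxybenzoate | C[Si](C)(C)CCOC(=O)c1c(O)cc(OCC=C)cc1OCC=C | intermediate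
4 | 2-(trimethylsilyl)ethyl 3-allyl-6-(allyloxy)-2,4-dihydroxybenzoate (not isolated) | C[Si](C)(C)CCOC(=O)c1c(O)c(CC=C)c(O)cc1OCC=C | intermediate
5 | 2-(trimethylsilyl)ethyl 3,5-diallyl-2,4,6-trihydroxybenzoate | C[Si](C)(C)CCOC(=O)c1c(O)c(CC=C)c(O)c(CC=C)c1O | intermediate
6 | 2-(trimethylsilyl)ethyl 3,5-diallyl-4-[(tert-butyldimethylsilyl)oxy]-2,6-dihydroxybenzoate | C[Si](C)(C)CCOC(=O)c1c(O)c(CC=C)c(O[Si](C)(C)C(C)(C)C)c(CC=C)c1O | intermediate
7 | 2-(trimethylsilyl)ethyl 4-[(tert-butyldimethylsilyl)oxy]-2,6-dihydroxy-3,5-bis(3-methylbut-2-en-1-yl)benzoate (fragment A) | C[Si](C)(C)CCOC(=O)c1c(O)c(CC=C(C)C)c(O[Si](C)(C)C(C)(C)C)c(CC=C(C)C)c1O | intermediate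
8 | 2-methylbut-3-en-2-ol | C=CC(C)(C)O | starting material
9 | lithium 2-methylbut-3-en-2-olate (not isolated) | [Li+].[O-]C(C)(C)C=C | intermediate
10 | methyl (2-methylbut-3-en-2-yl) carbonate | COC(=O)OC(C)(C)C=C | intermediate
11 | 2,5-dimethoxybenzaldehyde | COc1ccc(OC)c(C=O)c1 | starting material
12 | 2,5-dimethoxyphenyl formate (not isolated) | COc1ccc(OC)c(OC=O)c1 | intermediate
13 | 2,5-dimethoxyphenol | COc1ccc(OC)c(O)c1 | intermediate
14 | 2-(hydroxymethyl)-3,6-dimethoxyphenol (present as its magnesium salt, drawn neutral, not isolated) | COc1ccc(OC)c(CO)c1O | intermediate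
15 | 2-hydroxy-3,6-dimethoxybenzaldehyde | COc1ccc(OC)c(C=O)c1O | intermediate
16 | 5-bromo-2-hydroxy-3,6-dimethoxybenzaldehyde | COc1cc(Br)c(OC)c(C=O)c1O | intermediate
17 | 5-bromo-3,6-dimethoxy-2-[(2-methylbut-3-en-2-yl)oxy]benzaldehyde | COc1cc(Br)c(OC)c(C=O)c1OC(C)(C)C=C | intermediate
18 | 1-bromo-2,5-dimethoxy-4-[(2-methylbut-3-en-2-yl)oxy]-3-vinylbenzene | COc1cc(Br)c(OC)c(C=C)c1OC(C)(C)C=C | intermediate
19 | 6-bromo-5,8-dimethoxy-2,2-dimethyl-2H-chromene | COc1cc(Br)c(OC)c2C=CC(C)(C)Oc12 | intermediate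
20 | 6-bromo-2,2-dimethyl-2H-chromene-5,8-dione (fragment B) | CC1(C)C=CC2=C(O1)C(=O)C=C(Br)C2=O | intermediate
21 | monosodium phenoxide of 7 (not isolated) | [Na+].C[Si](C)(C)CCOC(=O)c1c(O)c(CC=C(C)C)c(O[Si](C)(C)C(C)(C)C)c(CC=C(C)C)c1[O-] | intermediate
22 | 2-(trimethylsilyl)ethyl 4-[(tert-butyldimethylsilyl)oxy]-2-[(2,2-dimethyl-5,8-dioxo-5,8-dihydro-2H-chromen-6-yl)oxy]-6-hydroxy-3,5-bis(3-methylbut-2-en-1-yl)benzoate | C[Si](C)(C)CCOC(=O)c1c(O)c(CC=C(C)C)c(O[Si](C)(C)C(C)(C)C)c(CC=C(C)C)c1OC1=CC(=O)C2=C(C=CC(C)(C)O2)C1=O | intermediate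
23 | 2-(trimethylsilyl)ethyl 4-[(tert-butyldimethylsilyl)oxy]-2-[(5,8-dihydroxy-2,2-dimethyl-2H-chromen-6-yl)oxy]-6-hydroxy-3,5-bis(3-methylbut-2-en-1-yl)benzoate | C[Si](C)(C)CCOC(=O)c1c(O)c(CC=C(C)C)c(O[Si](C)(C)C(C)(C)C)c(CC=C(C)C)c1Oc1cc(O)c2OC(C)(C)C=Cc2c1O | intermediate
24 | 2-[(5,8-dihydroxy-2,2-dimethyl-2H-chromen-6-yl)oxy]-4,6-dihydroxy-3,5-bis(3-methylbut-2-en-1-yl)benzoic acid | OC(=O)c1c(O)c(CC=C(C)C)c(O)c(CC=C(C)C)c1Oc1cc(O)c2OC(C)(C)C=Cc2c1O | intermediate
25 | O-acylisourea of 24 with DCC (not isolated) | O=C(OC(=NC1CCCCC1)NC1CCCCC1)c1c(O)c(CC=C(C)C)c(O)c(CC=C(C)C)c1Oc1cc(O)c2OC(C)(C)C=Cc2c1O | intermediate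
26 | garcinisidone E (achiral) | CC(C)=CCc1c(O)c(CC=C(C)C)c2c(c1O)C(=O)Oc1c(cc(O)c3c1C=CC(C)(C)O3)O2 | target

**Counts**
Total step count: 17.
Longest linear sequence: 11 steps (11 to 26, steps 7–17). The other branches are 1 to 26 (9 steps) and 8 to 26 (9 steps).

**Three steps most likely to fail**

Risk at step 10. The phenol is hindered and acidic, so the tertiary ether may re-ionise on palladium and drift to the linear prenyl ether. The fallback sets out from 16 and comes back at 17, and it builds the tertiary C–O bond without an allyl-metal species. Copper-catalysed propargylation of 16 with 3-chloro-3-methylbut-1-yne (CuCl2 1 mol %, DBU, MeCN, 0 °C) gives 5-bromo-3,6-dimethoxy-2-[(2-methylbut-3-yn-2-yl)oxy]benzaldehyde F1. Semi-hydrogenation of its alkyne (H2, Pd/CaCO3 poisoned with Pb(OAc)2, quinoline, EtOAc) then gives 17. Carbonate 10 is not needed on this path.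

Risk at step 14. The chelated, doubly flanked phenoxide is a weak nucleophile, and the bromoquinone is sensitive to base and to electron transfer. The fallback sets out from 19 (together with 7) and comes back at 22. It makes the ether at the arene oxidation level and oxidises afterwards. Bromine–lithium exchange on 19 (n-BuLi, THF, −78 °C), B(OiPr)3 and aqueous NH4Cl give (5,8-dimethoxy-2,2-dimethyl-2H-chromen-6-yl)boronic acid F2. Chan–Evans–Lam coupling of F2 with 7 (Cu(OAc)2, pyridine, 4 Å sieves, CH2Cl2, air, rt) tolerates di-ortho-substituted phenols. It gives 2-(trimethylsilyl)ethyl 4-[(tert-butyldimethylsilyl)oxy]-2-[(5,8-dimethoxy-2,2-dimethyl-2H-chromen-6-yl)oxy]-6-hydroxy-3,5-bis(3-methylbut-2-en-1-yl)benzoate F3. Brief treatment with (NH4)2Ce(NO3)6 in MeCN/H2O at 0 °C oxidises the far more electron-rich ring C selectively and gives 22.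

Risk at step 17. The unprotected seco acid 24 is air-sensitive and prone to decarboxylation, and it can oligomerise or form an N-acylurea. The fallback sets out from 22 and comes back at 26. It activates the acid before the nucleophile exists.
- Bu4NF on quinone 22 gives the air-stable 2-[(2,2-dimethyl-5,8-dioxo-5,8-dihydro-2H-chromen-6-yl)oxy]-4,6-dihydroxy-3,5-bis(3-methylbut-2-en-1-yl)benzoic acid F4.
- DCC and C6F5OH convert F4 into its isolable pentafluorophenyl ester F5.
- Na2S2O4 in THF/pH 7 buffer then reduces the quinone to the pentafluorophenyl ester of seco acid 24 F6.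
- The newly freed C5 hydroxyl of F6 closes onto the active ester in the same flask on addition of iPr2NEt (reduction-triggered lactonisation) and gives 26.

**Further compounds**
F1 | step 10 | 5-bromo-3,6-dimethoxy-2-[(2-methylbut-3-yn-2-yl)oxy]benzaldehyde | COc1cc(Br)c(OC)c(C=O)c1OC(C)(C)C#C
F2 | step 14 | (5,8-dimethoxy-2,2-dimethyl-2H-chromen-6-yl)boronic acid | COc1cc(B(O)O)c(OC)c2C=CC(C)(C)Oc12
F3 | step 14 | 2-(trimethylsilyl)ethyl 4-[(tert-butyldimethylsilyl)oxy]-2-[(5,8-dimethoxy-2,2-dimethyl-2H-chromen-6-yl)oxy]-6-hydroxy-3,5-bis(3-methylbut-2-en-1-yl)benzoate | C[Si](C)(C)CCOC(=O)c1c(O)c(CC=C(C)C)c(O[Si](C)(C)C(C)(C)C)c(CC=C(C)C)c1Oc1cc(OC)c2OC(C)(C)C=Cc2c1OC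
F4 | step 17 | 2-[(2,2-dimethyl-5,8-dioxo-5,8-dihydro-2H-chromen-6-yl)oxy]-4,6-dihydroxy-3,5-bis(3-methylbut-2-en-1-yl)benzoic acid | OC(=O)c1c(O)c(CC=C(C)C)c(O)c(CC=C(C)C)c1OC1=CC(=O)C2=C(C=CC(C)(C)O2)C1=O
F5 | step 17 | pentafluorophenyl ester of F4 | O=C(Oc1c(F)c(F)c(F)c(F)c1F)c1c(O)c(CC=C(C)C)c(O)c(CC=C(C)C)c1OC1=CC(=O)C2=C(C=CC(C)(C)O2)C1=O
F6 | step 17 | pentafluorophenyl ester of seco acid 24 | O=C(Oc1c(F)c(F)c(F)c(F)c1F)c1c(O)c(CC=C(C)C)c(O)c(CC=C(C)C)c1Oc1cc(O)c2OC(C)(C)C=Cc2c1O
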